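**Retrosynthetic overview**

1. The C9–O bond is made last: reagent-controlled allylic C–H hydroxylation (ene/[2,3]) of the deoxy acetate with a new chiral oxo-selenium reagent.
2. Side chain: hydroboration of a vinyl group and alkyl–alkyl Suzuki coupling with (R)-3-bromo-2-methylpropyl acetate (the C2' centre comes from the chiral pool).
3. Six-membered ring (formed second and last): methyl cross-coupling of an enol triflate made from a spiro-cyclohexenone, itself closed by intramolecular aldol condensation.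
4. Spiro carbon: convex-face alkylation of the dihydronepetalactone enolate, with the side chain tied back in the lactone.
5. Five-membered ring (first, from the chiral pool): (4aS,7S,7aR)-nepetalactone supplies C1 and C4; its hydrogenation sets the side-chain methine.

Assumption: (4aS,7S,7aR)-nepetalactone, the main constituent of commercial catnip oil, is taken as a cheap commercial starting material.
Assumption: the selenium reagent of step 11 is prepared beforehand from SeOCl2, Et3N and commercial enantiopure N,N'-ditosyl-1,2-diphenylethylenediamine; this reagent preparation is not counted as a step.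
Numbering used in the text: spiro[4.5]decane, C1 (side chain), C4 (methyl), C5 (spiro), C7=C8 (C8 methyl), C9 (carbinol).

**Route**

Step 1
Reactants: 1 (4aS,7S,7aR)-4,7-dimethyl-5,6,7,7a-tetrahydrocyclopenta[c]pyran-1(4aH)-one (nepetalactone)
Product: 2 (4S,4aR,7S,7aR)-4,7-dimethylhexahydrocyclopenta[c]pyran-1(3H)-one (dihydronepetalactone)
Conditions: H2 (3 bar), 5% Pd/C, EtOAc, 23 °C
Reagents that add atoms: none
Why: Heterogeneous catalytic hydrogenation adds H2 to the enol-lactone double bond from the convex face of the cis-fused bicycle (syn to H-4a), which sets C4 as S and leaves the three chiral-pool centres untouched.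

Step 2
Reactants: 2 dihydronepetalactone; 3 2-(2-bromoethyl)-2-methyl-1,3-dioxolane
Product: 5 (4S,4aR,7S,7aR)-4,7-dimethyl-7a-[2-(2-methyl-1,3-dioxolan-2-yl)ethyl]hexahydrocyclopenta[c]pyran-1(3H)-one, via lithium enolate 4 (not isolated)
Conditions: LiN(i-Pr)2, THF, −78 °C; DMPU, 3, n-Bu4NI (0.2 eq), −78 → 23 °C
Reagents that add atoms: none
Why: Lactone enolate alkylation: ring-fusion enolate 4 is alkylated on the convex face so that the cis ring fusion is kept, which puts the new arm cis to the C7 methyl and leaves the carbonyl carbon cis to the side-chain carbon, fixing the future spiro centre (7aR).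

Step 3
Reactants: 5 alkylated lactone
Product: 6 (2S)-2-{(1R,2R,3S)-2-(hydroxymethyl)-3-methyl-2-[2-(2-methyl-1,3-dioxolan-2-yl)ethyl]cyclopentyl}propan-1-ol
Conditions: LiAlH4, THF, 0 → 40 °C
Reagents that add atoms: none
Why: LiAlH4 ester reduction opens the hindered lactone to the diol without touching the dioxolane or any stereocentre.

Step 4
Reactants: 6 diol
Product: 7 (1R,2R,5S)-5-methyl-1-[2-(2-methyl-1,3-dioxolan-2-yl)ethyl]-2-[(2S)-1-oxopropan-2-yl]cyclopentane-1-carbaldehyde
Conditions: Dess–Martin periodinane (2.5 eq), NaHCO3, CH2Cl2, 0 → 23 °C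
Reagents that add atoms: none
Why: Dess–Martin oxidation of both primary alcohols under buffered, non-epimerising conditions; the ring aldehyde cannot enolise and the α-methyl aldehyde is used at once.

Step 5
Reactants: 7 dialdehyde
Product: 8 (1R,2R,5S)-2-[(2R)-but-3-en-2-yl]-5-methyl-1-[2-(2-methyl-1,3-dioxolan-2-yl)ethyl]cyclopentane-1-carbaldehyde
Conditions: Ph3PCH3Br (1.05 eq), KN(SiMe3)2 (1.0 eq), THF, −78 → −20 °C
Reagents that add atoms: methyltriphenylphosphonium bromide, C[P+](c1ccccc1)(c1ccccc1)c1ccccc1.[Br-]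
Why: Wittig methylenation with one equivalent of ylide at low temperature takes the unhindered α-branched aldehyde and not the neopentyl-type aldehyde on the fully substituted ring carbon.

Step 6
Reactants: 8 vinyl aldehyde acetal
Product: 10 (1R,4S,5S)-1-[(2R)-but-3-en-2-yl]-4-methylspiro[4.5]dec-6-en-8-one, via keto-aldehyde 9 (not isolated)
Conditions: 1 M HCl, THF, 23 °C; then KOH, MeOH, 50 °C
Reagents that add atoms: water, O
Why: Acetal hydrolysis then intramolecular aldol condensation (the ring-closing half of a Robinson annulation): only the methyl-ketone enolate can reach the non-enolisable aldehyde through a six-membered transition state, which closes the cyclohexenone and completes the spiro[4.5]decane without a new stereocentre.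

Step 7
Reactants: 10 spiro-enone
Product: 12 (1R,4S,5R)-1-[(2R)-but-3-en-2-yl]-4-methylspiro[4.5]dec-7-en-8-yl trifluoromethanesulfonate, via lithium enolate 11 (not isolated)
Conditions: LiBH(s-Bu)3, THF, −78 °C; PhNTf2, −78 → 0 °C
Reagents that add atoms: N-phenylbis(trifluoromethanesulfonimide), O=S(=O)(N(c1ccccc1)S(=O)(=O)C(F)(F)F)C(F)(F)F
Why: Conjugate (1,4) reduction of the β-unsubstituted enone by the bulky borohydride gives the regiodefined C7=C8 enolate 11, trapped on oxygen as the enol triflate, so the double bond is fixed on the side of the former aldehyde carbon.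

Step 8
Reactants: 12 enol triflate
Product: 13 (1R,4S,5R)-1-[(2R)-but-3-en-2-yl]-4,8-dimethylspiro[4.5]dec-7-ene
Conditions: MeMgBr, Fe(acac)3 (5 mol%), THF/NMP, −30 → 0 °C
Reagents that add atoms: methylmagnesium bromide, C[Mg]Br
Why: Iron-catalysed Kumada-type cross-coupling of an alkenyl triflate with MeMgBr replaces OTf by CH3 with the double bond held in place; the terminal vinyl group is inert.

Step 9
Reactants: 14 (2R)-3-bromo-2-methylpropan-1-ol
Product: 15 (2R)-3-bromo-2-methylpropyl acetate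
Conditions: Ac2O, pyridine, DMAP (cat.), CH2Cl2, 0 °C
Reagents that add atoms: acetic anhydride, CC(=O)OC(C)=O
Why: Standard acetylation of the primary alcohol; the stereocentre is not involved.

Step 10
Reactants: 13 diene; 15 bromo acetate
Product: 17 (2S,6R)-6-[(1R,4S,5R)-4,8-dimethylspiro[4.5]dec-7-en-1-yl]-2-methylheptyl acetate, via B-alkyl-9-BBN 16 (not isolated)
Conditions: 9-BBN-H, THF, 0 → 23 °C; then 15, Pd(OAc)2 (4 mol%), PCy3 (8 mol%), K3PO4·H2O, THF, 23 °C
Reagents that add atoms: none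
Why: Anti-Markovnikov hydroboration of the monosubstituted alkene only (9-BBN leaves the trisubstituted ring alkene alone) followed by B-alkyl Suzuki–Miyaura alkyl–alkyl coupling with the primary bromide completes the chain and brings in the (2S) centre unchanged from the chiral pool.

Step 11
Reactants: 17 deoxy acetate
Product: 20 (2S,6R)-6-[(1R,4S,5S,9S)-9-hydroxy-4,8-dimethylspiro[4.5]dec-7-en-1-yl]-2-methylheptyl acetate, via allylic seleninamide 18 (not isolated), via selenenate ester 19 (not isolated)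
Conditions: selenium reagent (1.3 eq) of the handedness that delivers the (9S) alcohol, 4 Å MS, CH2Cl2, −40 → 0 °C; then aq. NaHCO3
Reagents that add atoms: trans-1,3-bis(4-methylbenzenesulfonyl)-4,5-diphenyl-1,3,2-diazaselenolidine 2-oxide, O=[Se]1N(S(=O)(=O)c2ccc(C)cc2)C(c2ccccc2)C(c2ccccc2)N1S(=O)(=O)c1ccc(C)cc1
Why: Proposed new method: a C2-symmetric oxo-selenium reagent (tetravalent selenium in a bis-N-sulfonyl diazaselenolidine) acts as a chiral SeO2 equivalent; its electron-poor Se=O adds to the alkene in an ene reaction, selenium bonding to the less substituted C7 and taking H from the ring CH2 at C9 (the site the Guillemonat rules give for SeO2 on a 1-methylcyclohexene), ring-opening gives allylic seleninamide 18, and its suprafacial [2,3]-sigmatropic shift returns the double bond to C7=C8 and puts oxygen on C9 on the face the reagent first attacked (syn to C1), so the chiral sulfonamide pocket and not the distant spiro centre picks the (9S) face; hydrolysis of the divalent-selenium ester 19 frees the alcohol; the closest known chemistry is the SeO2/t-BuOOH allylic hydroxylation and the imidoselenium ene/[2,3] allylic amination.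

**Compound list**

1 | (4aS,7S,7aR)-4,7-dimethyl-5,6,7,7a-tetrahydrocyclopenta[c]pyran-1(4aH)-one (nepetalactone) | C[C@H]1CC[C@@H]2C(C)=COC(=O)[C@H]12 | starting material
2 | (4S,4aR,7S,7aR)-4,7-dimethylhexahydrocyclopenta[c]pyran-1(3H)-one (dihydronepetalactone) | C[C@H]1CC[C@@H]2[C@H](C)COC(=O)[C@H]12 | intermediate
3 | 2-(2-bromoethyl)-2-methyl-1,3-dioxolane | CC1(CCBr)OCCO1 | starting material
4 | lithium enolate of 2 (lithium (4S,4aR,7S)-4,7-dimethyl-3,4,4a,5,6,7-hexahydrocyclopenta[c]pyran-1-olate) | C[C@H]1CC[C@@H]2[C@H](C)COC([O-])=C12.[Li+] | intermediate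
5 | (4S,4aR,7S,7aR)-4,7-dimethyl-7a-[2-(2-methyl-1,3-dioxolan-2-yl)ethyl]hexahydrocyclopenta[c]pyran-1(3H)-one | C[C@H]1CC[C@@H]2[C@H](C)COC(=O)[C@]12CCC3(C)OCCO3 | intermediate
6 | (2S)-2-{(1R,2R,3S)-2-(hydroxymethyl)-3-methyl-2-[2-(2-methyl-1,3-dioxolan-2-yl)ethyl]cyclopentyl}propan-1-ol | C[C@H]1CC[C@H]([C@H](C)CO)[C@@]1(CO)CCC2(C)OCCO2 | intermediate
7 | (1R,2R,5S)-5-methyl-1-[2-(2-methyl-1,3-dioxolan-2-yl)ethyl]-2-[(2S)-1-oxopropan-2-yl]cyclopentane-1-carbaldehyde | C[C@H]1CC[C@H]([C@H](C)C=O)[C@@]1(C=O)CCC2(C)OCCO2 | intermediate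
8 | (1R,2R,5S)-2-[(2R)-but-3-en-2-yl]-5-methyl-1-[2-(2-methyl-1,3-dioxolan-2-yl)ethyl]cyclopentane-1-carbaldehyde | C[C@H]1CC[C@H]([C@H](C)C=C)[C@@]1(C=O)CCC2(C)OCCO2 | intermediate
9 | (1R,2R,5S)-2-[(2R)-but-3-en-2-yl]-5-methyl-1-(3-oxobutyl)cyclopentane-1-carbaldehyde | C[C@H]1CC[C@H]([C@H](C)C=C)[C@@]1(C=O)CCC(C)=O | intermediate
10 | (1R,4S,5S)-1-[(2R)-but-3-en-2-yl]-4-methylspiro[4.5]dec-6-en-8-one | C[C@H]1CC[C@H]([C@H](C)C=C)[C@]12C=CC(=O)CC2 | intermediate
11 | lithium (1R,4S,5R)-1-[(2R)-but-3-en-2-yl]-4-methylspiro[4.5]dec-7-en-8-olate | C[C@H]1CC[C@H]([C@H](C)C=C)[C@]12CC=C([O-])CC2.[Li+] | intermediate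
12 | (1R,4S,5R)-1-[(2R)-but-3-en-2-yl]-4-methylspiro[4.5]dec-7-en-8-yl trifluoromethanesulfonate | C[C@H]1CC[C@H]([C@H](C)C=C)[C@]12CC=C(OS(=O)(=O)C(F)(F)F)CC2 | intermediate
13 | (1R,4S,5R)-1-[(2R)-but-3-en-2-yl]-4,8-dimethylspiro[4.5]dec-7-ene | C[C@H]1CC[C@H]([C@H](C)C=C)[C@]12CC=C(C)CC2 | intermediate
14 | (2R)-3-bromo-2-methylpropan-1-ol | OC[C@@H](C)CBr | starting material
15 | (2R)-3-bromo-2-methylpropyl acetate | CC(=O)OC[C@@H](C)CBr | intermediate
16 | 9-{(3R)-3-[(1R,4S,5R)-4,8-dimethylspiro[4.5]dec-7-en-1-yl]butyl}-9-borabicyclo[3.3.1]nonane | C[C@H]1CC[C@H]([C@H](C)CCB3C4CCCC3CCC4)[C@]12CC=C(C)CC2 | intermediate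
17 | (2S,6R)-6-[(1R,4S,5R)-4,8-dimethylspiro[4.5]dec-7-en-1-yl]-2-methylheptyl acetate | CC(=O)OC[C@@H](C)CCC[C@@H](C)[C@H]1CC[C@H](C)[C@@]12CC=C(C)CC2 | intermediate
18 | allylic seleninamide (ene adduct): 17 with the double bond moved to C8=C9 and, at C7 (R, face syn to C1), an Se(=O)–N(Ts)–CH(Ph)–CH(Ph)–NHTs group from the trans reagent (diamine carbons drawn without their configuration here, in 19 and in the reagent itself) | CC(=O)OC[C@@H](C)CCC[C@@H](C)[C@H]1CC[C@H](C)[C@@]12C[C@@H]([Se](=O)N(S(=O)(=O)c3ccc(C)cc3)C(c3ccccc3)C(c3ccccc3)NS(=O)(=O)c3ccc(C)cc3)C(C)=CC2 | intermediate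
19 | selenenate ester: 20 with its (9S) oxygen bound as O–Se–N(Ts)–CH(Ph)–CH(Ph)–NHTs, diamine carbons as in 18 | CC(=O)OC[C@@H](C)CCC[C@@H](C)[C@H]1CC[C@H](C)[C@@]12CC=C(C)[C@@H](O[Se]N(S(=O)(=O)c3ccc(C)cc3)C(c3ccccc3)C(c3ccccc3)NS(=O)(=O)c3ccc(C)cc3)C2 | intermediate
20 | (2S,6R)-6-[(1R,4S,5S,9S)-9-hydroxy-4,8-dimethylspiro[4.5]dec-7-en-1-yl]-2-methylheptyl acetate | CC(=O)OC[C@@H](C)CCC[C@@H](C)[C@H]1CC[C@H](C)[C@@]12CC=C(C)[C@@H](O)C2 | target

**Step count and risks**

Total step count: 11. Longest linear sequence: 10 (steps 1–8, 10 and 11; step 9 prepares the coupling partner).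

Three steps most likely to fail:

Step 2 (alkylation of a hindered ring-fusion enolate with an unactivated bromide; the face of attack fixes the spiro centre). The fallback sets out from 2 and comes back at 9, which closes to 10 as in step 6. Lactone 2 is opened with MeNH(OMe)·HCl and i-PrMgCl to the hydroxy Weinreb amide (1R,2R,5S)-2-[(2S)-1-hydroxypropan-2-yl]-N-methoxy-N,5-dimethylcyclopentane-1-carboxamide F1. Dess–Martin oxidation gives (1R,2R,5S)-N-methoxy-N,5-dimethyl-2-[(2S)-1-oxopropan-2-yl]cyclopentane-1-carboxamide F2. Wittig methylenation (Ph3PCH3Br, KN(SiMe3)2) gives (1R,2R,5S)-2-[(2R)-but-3-en-2-yl]-N-methoxy-N,5-dimethylcyclopentane-1-carboxamide F3, and i-Bu2AlH reduces it to (1R,2R,5S)-2-[(2R)-but-3-en-2-yl]-5-methylcyclopentane-1-carbaldehyde F4. Its pyrrolidine enamine 1-{[(2R,5S)-2-[(2R)-but-3-en-2-yl]-5-methylcyclopentylidene]methyl}pyrrolidine F5 is added to methyl vinyl ketone (Stork enamine Michael addition) on the face opposite the branched butenyl group, and aqueous acetic acid hydrolysis gives keto-aldehyde 9. Here the spiro centre rests on open-chain steric bias instead of on the ring fusion.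

Step 10 (alkyl–alkyl Suzuki coupling with a β-branched primary bromide, slow in oxidative addition). The fallback sets out from 13 and comes back at 17, with the polarity reversed. Hydroboration of 13 with 9-BBN-H and NaOH/H2O2 oxidation gives (3R)-3-[(1R,4S,5R)-4,8-dimethylspiro[4.5]dec-7-en-1-yl]butan-1-ol F6. I2, PPh3 and imidazole convert it to (1R,4S,5R)-1-[(2R)-4-iodobutan-2-yl]-4,8-dimethylspiro[4.5]dec-7-ene F7. Zinc insertion into 15 (Zn, LiCl, THF) gives [(2R)-3-acetoxy-2-methylpropyl]zinc bromide F8. Negishi alkyl–alkyl coupling of F7 with F8 (Pd2(dba)3, P(c-C5H9)3, N-methylimidazole, THF/NMP, 80 °C) gives 17.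

Step 11 (the proposed new hydroxylation). The reagent may be too weak an enophile, may attack the allylic methyl, or may show poor face selectivity. The fallback uses known chemistry, sets out from 17 and comes back at 20. SeO2 (0.5 eq) and t-BuOOH in CH2Cl2 oxidise C9 without stereocontrol to a mixture of 20, its epimer (2S,6R)-6-[(1R,4S,5S,9R)-9-hydroxy-4,8-dimethylspiro[4.5]dec-7-en-1-yl]-2-methylheptyl acetate F9 and some enone. Dess–Martin oxidation converges the mixture on (2S,6R)-6-[(1R,4S,5S)-4,8-dimethyl-9-oxospiro[4.5]dec-7-en-1-yl]-2-methylheptyl acetate F10. Corey–Bakshi–Shibata reduction with (R)-2-methyl-CBS-oxazaborolidine and BH3·SMe2 (THF, −30 °C), with the α-methyl alkenyl side as the large group, gives the (9S) alcohol 20 and leaves the acetate alone.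

**Further compounds**

F1 | step 2 | (1R,2R,5S)-2-[(2S)-1-hydroxypropan-2-yl]-N-methoxy-N,5-dimethylcyclopentane-1-carboxamide | C[C@H]1CC[C@H]([C@H](C)CO)[C@@H]1C(=O)N(C)OC
F2 | step 2 | (1R,2R,5S)-N-methoxy-N,5-dimethyl-2-[(2S)-1-oxopropan-2-yl]cyclopentane-1-carboxamide | C[C@H]1CC[C@H]([C@H](C)C=O)[C@@H]1C(=O)N(C)OC
F3 | step 2 | (1R,2R,5S)-2-[(2R)-but-3-en-2-yl]-N-methoxy-N,5-dimethylcyclopentane-1-carboxamide | C[C@H]1CC[C@H]([C@H](C)C=C)[C@@H]1C(=O)N(C)OC
F4 | step 2 | (1R,2R,5S)-2-[(2R)-but-3-en-2-yl]-5-methylcyclopentane-1-carbaldehyde | C[C@H]1CC[C@H]([C@H](C)C=C)[C@@H]1C=O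
F5 | step 2 | 1-{[(2R,5S)-2-[(2R)-but-3-en-2-yl]-5-methylcyclopentylidene]methyl}pyrrolidine | C[C@H]1CC[C@H]([C@H](C)C=C)C1=CN1CCCC1
F6 | step 10 | (3R)-3-[(1R,4S,5R)-4,8-dimethylspiro[4.5]dec-7-en-1-yl]butan-1-ol | C[C@H]1CC[C@H]([C@H](C)CCO)[C@]12CC=C(C)CC2
F7 | step 10 | (1R,4S,5R)-1-[(2R)-4-iodobutan-2-yl]-4,8-dimethylspiro[4.5]dec-7-ene | C[C@H]1CC[C@H]([C@H](C)CCI)[C@]12CC=C(C)CC2
F8 | step 10 | [(2R)-3-acetoxy-2-methylpropyl]zinc bromide | CC(=O)OC[C@@H](C)C[Zn]Br
F9 | step 11 | (2S,6R)-6-[(1R,4S,5S,9R)-9-hydroxy-4,8-dimethylspiro[4.5]dec-7-en-1-yl]-2-methylheptyl acetate | CC(=O)OC[C@@H](C)CCC[C@@H](C)[C@H]1CC[C@H](C)[C@@]12CC=C(C)[C@H](O)C2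
F10 | step 11 | (2S,6R)-6-[(1R,4S,5S)-4,8-dimethyl-9-oxospiro[4.5]dec-7-en-1-yl]-2-methylheptyl acetate | CC(=O)OC[C@@H](C)CCC[C@@H](C)[C@H]1CC[C@H](C)[C@@]12CC=C(C)C(=O)C2
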